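**Plan**

1. Retrosynthesis: cut the C6–O acyl bond of the p-coumarate, take C4=C15 back to a C4 ketone and C1–H back to C1–SO2Ph, then cut C1–C2 and C5–C10 together in one retro-[4+2]. The open chain is cut at C9–C10, C8=C9, C3–C4 and C6–C7.
2. Enabling feature (eudesmane numbering): ring A (C1–C2–C3–C4–C5–C10) carries its only function at C4. Written as the C3=C4 silyl enol ether it is a cyclohexene, the adduct of diene C2=C3–C4(OSi)=C5 and alkene C1=C10. Ring B atoms C6–C9 are then the four-atom tether from diene terminus C5 to the methyl-bearing C10.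
3. Forward: C6–C7 (aldol), C8=C9 (Wittig), C9–C10 (B-alkyl Suzuki coupling) and C3–C4 (vinyl Grignard addition) give an acyclic triene. Rings A and B arise together in step 16, followed by C4 methylenation, loss of the sulfone and esterification.
4. Stereochemistry: C6 and C7 come from an auxiliary-controlled syn aldol, and C5 and C10 are relayed from them in the cycloaddition. The E vinyl sulfone comes from anti iodosulfonylation of propyne plus a retentive coupling, and the Z enol ether from soft enolisation.

Key step: step 16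

Remark: eudesmane atom numbers (C1–C15) are used for the carbons of every intermediate. The target is read as (5S,6S,7S,10R), that is 5α-H, 6α-O (equatorial), 7β-isopropyl (equatorial), 10β-methyl, trans-fused.

**Step 1**
Reactants: 1 (S)-4-benzyl-1,3-oxazolidin-2-one; 2 isovaleryl chloride
Product: 3 (4S)-4-benzyl-3-(3-methylbutanoyl)-1,3-oxazolidin-2-one
Conditions: Et3N, DMAP (cat.), CH2Cl2, 0 °C to rt
Reagents that add atoms: none
Why: DMAP-catalysed N-acylation of an oxazolidinone by an acid chloride is a standard entry to Evans imides and does not touch the auxiliary stereocentre.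

**Step 2**
Reactants: 4 propane-1,3-diol
Product: 6 3-[(4-methoxybenzyl)oxy]propan-1-ol, via sodium 3-hydroxypropan-1-olate 5 (not isolated)
Conditions: NaH, THF, 0 °C (diol in excess); then PMBCl, Bu4NI (cat.), rt
Reagents that add atoms: 4-methoxybenzyl chloride, COc1ccc(CCl)cc1
Why: Williamson etherification with the symmetrical diol in excess should stop at the mono-PMB ether.

**Step 3**
Reactants: 6 3-[(4-methoxybenzyl)oxy]propan-1-ol
Product: 7 3-[(4-methoxybenzyl)oxy]propanal
Conditions: TEMPO (cat.), PhI(OAc)2, CH2Cl2, rt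
Reagents that add atoms: none
Why: The TEMPO/PhI(OAc)2 oxidation takes a primary alcohol to the aldehyde without over-oxidation and leaves the PMB ether alone.

**Step 4**
Reactants: 3 (4S)-4-benzyl-3-(3-methylbutanoyl)-1,3-oxazolidin-2-one; 7 3-[(4-methoxybenzyl)oxy]propanal
Product: 10 (4S)-4-benzyl-3-[(2S,3R)-3-hydroxy-5-[(4-methoxybenzyl)oxy]-2-(propan-2-yl)pentanoyl]-1,3-oxazolidin-2-one, via dibutylboron (Z)-enolate 8 (not isolated), via boron aldolate 9 (not isolated)
Conditions: Bu2BOTf, Et3N, CH2Cl2, 0 °C; 7, −78 to 0 °C; then pH 7 buffer, MeOH, 30% H2O2, 0 °C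
Reagents that add atoms: none
Why: In the Evans syn aldol reaction the (Z)-boron enolate reacts through a closed Zimmerman–Traxler chair on the face away from the benzyl group, which forms C6–C7 and sets C7 (2S) and C6 (3R) as the syn pair that becomes 6α-O/7β-isopropyl.

**Step 5**
Reactants: 10 aldol adduct
Product: 11 (4S)-4-benzyl-3-[(2S,3R)-3-(tert-butyldimethylsilyloxy)-5-[(4-methoxybenzyl)oxy]-2-(propan-2-yl)pentanoyl]-1,3-oxazolidin-2-one
Conditions: TBSOTf, 2,6-lutidine, CH2Cl2, 0 °C
Reagents that add atoms: tert-butyldimethylsilyl triflate, CC(C)(C)[Si](C)(C)OS(=O)(=O)C(F)(F)F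
Why: Silyl triflate with lutidine silylates hindered secondary aldol hydroxyls under non-basic conditions, so neither retro-aldol cleavage nor epimerisation is expected.

**Step 6**
Reactants: 11 silylated imide
Product: 12 (2R,3R)-3-(tert-butyldimethylsilyloxy)-5-[(4-methoxybenzyl)oxy]-2-(propan-2-yl)pentan-1-ol
Conditions: LiBH4, THF–MeOH, 0 °C
Reagents that add atoms: none
Why: Reductive removal of the oxazolidinone with LiBH4 turns the imide carbonyl (C8) into CH2OH without enolisation, so C7 is kept (the descriptor changes only by priority).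

**Step 7**
Reactants: 12 primary alcohol
Product: 13 (2S,3R)-3-(tert-butyldimethylsilyloxy)-5-[(4-methoxybenzyl)oxy]-2-(propan-2-yl)pentanal
Conditions: DMP, CH2Cl2, rt
Reagents that add atoms: none
Why: Dess–Martin oxidation is neutral and fast, so the α-branched β-silyloxy aldehyde should form without epimerisation at C7 or elimination.

**Step 8**
Reactants: 13 aldehyde
Product: 14 (3R,4R)-3-(tert-butyldimethylsilyloxy)-1-[(4-methoxybenzyl)oxy]-4-(propan-2-yl)hex-5-ene
Conditions: Ph3PCH3Br, NaHMDS, THF, 0 °C; then 13, −78 °C to rt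
Reagents that add atoms: methyltriphenylphosphonium bromide, C[P+](c1ccccc1)(c1ccccc1)c1ccccc1.[Br-]
Why: Wittig methylenation with the unstabilised ylide adds to the aldehyde at low temperature faster than it enolises it, which brings in C9 and keeps C7.

**Step 9**
Reactants: 15 propyne; 16 sodium benzenesulfinate
Product: 18 (E)-2-iodo-1-(phenylsulfonyl)prop-1-ene, via benzenesulfonyl iodide 17 (not isolated)
Conditions: I2, EtOAc–H2O, rt; propyne (excess), visible light, rt
Reagents that add atoms: iodine, II
Why: In the radical-chain iodosulfonylation of a terminal alkyne the sulfonyl radical adds to the terminal carbon (C1) and iodine is delivered anti at C10, which gives the E isomer with methyl C14 cis to the sulfonyl group.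

**Step 10**
Reactants: 14 terminal alkene; 18 (E)-2-iodo-1-(phenylsulfonyl)prop-1-ene
Product: 20 (1E,5S,6R)-6-(tert-butyldimethylsilyloxy)-8-[(4-methoxybenzyl)oxy]-2-methyl-1-(phenylsulfonyl)-5-(propan-2-yl)oct-1-ene, via B-alkyl-9-BBN borane 19 (not isolated)
Conditions: 9-BBN-H, THF, 0 °C to rt; then 18, PdCl2(dppf) (cat.), aq. K3PO4, DMF, rt
Reagents that add atoms: none
Why: Anti-Markovnikov hydroboration of the monosubstituted alkene followed by B-alkyl Suzuki–Miyaura coupling forms C9–C10 with retention at the electron-poor vinyl iodide, so the chain ends up trans to the sulfonyl group.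

**Step 11**
Reactants: 20 PMB ether
Product: 21 (3R,4S,7E)-3-(tert-butyldimethylsilyloxy)-7-methyl-8-(phenylsulfonyl)-4-(propan-2-yl)oct-7-en-1-ol
Conditions: DDQ, CH2Cl2–pH 7 buffer, 0 °C
Reagents that add atoms: none
Why: Oxidative PMB cleavage with DDQ acts only on the electron-rich benzyl ether, so the electron-poor vinyl sulfone and the TBS ether are inert.

**Step 12**
Reactants: 21 primary alcohol
Product: 22 (3R,4S,7E)-3-(tert-butyldimethylsilyloxy)-7-methyl-8-(phenylsulfonyl)-4-(propan-2-yl)oct-7-enal
Conditions: DMP, CH2Cl2, rt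
Reagents that add atoms: none
Why: Dess–Martin oxidation gives the β-silyloxy aldehyde (C4) under neutral conditions that do not provoke elimination.

**Step 13**
Reactants: 22 aldehyde
Product: 23 (5R,6S,9E)-5-(tert-butyldimethylsilyloxy)-9-methyl-10-(phenylsulfonyl)-6-(propan-2-yl)deca-1,9-dien-3-ol (both C4 carbinol epimers)
Conditions: CH2=CHMgBr, THF, −78 °C
Reagents that add atoms: vinylmagnesium bromide, C=C[Mg]Br
Why: Grignard 1,2-addition to the aldehyde at −78 °C is much faster than any reaction with the β,β-disubstituted vinyl sulfone, and the new carbinol centre is erased in the next step.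

**Step 14**
Reactants: 23 allylic alcohol
Product: 24 (5R,6S,9E)-5-(tert-butyldimethylsilyloxy)-9-methyl-10-(phenylsulfonyl)-6-(propan-2-yl)deca-1,9-dien-3-one
Conditions: DMP, CH2Cl2, 0 °C to rt
Reagents that add atoms: none
Why: Dess–Martin oxidation of both allylic alcohol epimers converges on one vinyl ketone without base that could trigger Michael addition or loss of the C6 silyloxy group.

**Step 15**
Reactants: 24 vinyl ketone
Product: 25 (3Z,5S,6S,9E)-3,5-bis(tert-butyldimethylsilyloxy)-9-methyl-10-(phenylsulfonyl)-6-(propan-2-yl)deca-1,3,9-triene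
Conditions: TBSOTf, Et3N, Et2O, −78 to 0 °C
Reagents that add atoms: tert-butyldimethylsilyl triflate, CC(C)(C)[Si](C)(C)OS(=O)(=O)C(F)(F)F
Why: Soft enolisation with silyl triflate and amine can only remove a C5 proton because the vinyl side has none, should give the preferred Z enol ether in which C6 lies trans to C3 on the outside of the diene, and avoids a free enolate that could expel the C6 silyloxy group.

**Step 16**
Reactants: 25 acyclic (E)-vinyl sulfone (Z)-2-silyloxydiene triene
Product: 26 (1R,5S,6S,7S,10R)-4,6-bis(tert-butyldimethylsilyloxy)-1-(phenylsulfonyl)-15-noreudesm-3-ene (trans-fused; 1β-SO2Ph; 5α-H; 6α-OTBS; 7β-isopropyl; 10β-methyl)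
Conditions: PhMe (0.01 M), BHT (cat.), base-washed sealed tube, 175 °C
Reagents that add atoms: none
Why: On heating, the triene should undergo a concerted, asynchronous, normal-electron-demand [4+2] cycloaddition in which the enol-ether carbon C5 (largest HOMO coefficient of the C2=C3–C4(OTBS)=C5 diene) bonds to C10, the β-carbon of the C1=C10 vinyl sulfone, and C2 bonds to C1, so that polarity and tether ask for the same regiochemistry. The closest known reaction type is the type 1 intramolecular Diels–Alder reaction of 1,7,9-decatrienes, known both for 2-silyloxydienes made from vinyl ketones and for (E)-vinyl sulfone dienophiles. Ring A (C1–C2–C3–C4–C5–C10) is closed as the cyclohexene of the cycloaddition itself, and ring B (C5–C6–C7–C8–C9–C10) is closed by the same C5–C10 bond with the C6–C9 tether folded as a chair. C5 and C10 are controlled by C6 and C7: A(1,3) strain with the cis OTBS group on C4 holds H6 in the diene plane, which leaves only the chair with the C6 OTBS and C7 isopropyl groups equatorial and thereby fixes which diene face meets which alkene face (C14 axial and β, H5 α). The trans fusion needs the tether exo and the methyl and sulfonyl groups endo, and this is secured because the cis-forming fold would push C7 against the C4 OTBS group, while C1 follows from suprafacial addition to the E alkene (sulfonyl cis to C14, equatorial) and is deleted in step 19. A 1,5-hydrogen shift cannot compete because C6 sits on the outside of the diene, and BHT and high dilution hold back radical and bimolecular pathways.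

**Step 17**
Reactants: 26 cycloadduct
Product: 27 (1R,5S,6S,7S,10R)-6-(tert-butyldimethylsilyloxy)-1-(phenylsulfonyl)-15-noreudesman-4-one
Conditions: 1 M HCl, THF, 0 °C
Reagents that add atoms: none
Why: Mild acid hydrolysis of the silyl enol ether protonates C3, so the C5 stereocentre made in step 16 is not involved, and the crowded secondary C6 TBS ether is cleaved far more slowly than the enol ether.

**Step 18**
Reactants: 27 ketone
Product: 28 (1R,5S,6S,7S,10R)-6-(tert-butyldimethylsilyloxy)-1-(phenylsulfonyl)eudesm-4(15)-ene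
Conditions: Zn, CH2Br2, TiCl4, THF (aged at 5 °C); then 27, CH2Cl2, rt
Reagents that add atoms: dibromomethane, BrCBr
Why: Takai–Lombardo methylenation uses a non-basic gem-dimetallic reagent, so the hindered C4 ketone should be converted without enolisation, which protects C5 from epimerisation and the β-silyloxy group at C6 from elimination.

**Step 19**
Reactants: 28 sulfone
Product: 29 (5S,6S,7S,10R)-6-(tert-butyldimethylsilyloxy)eudesm-4(15)-ene
Conditions: 6% Na(Hg), Na2HPO4, MeOH–THF, 0 °C to rt
Reagents that add atoms: none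
Why: Reductive desulfonylation by electron transfer from buffered sodium amalgam replaces the C1–S bond by C1–H, while the isolated exocyclic alkene and the silyl ether are inert.

**Step 20**
Reactants: 29 silyl ether
Product: 30 (5S,6S,7S,10R)-eudesm-4(15)-en-6-ol (6α-OH)
Conditions: TBAF, THF, 50 °C
Reagents that add atoms: none
Why: Fluoride-driven desilylation breaks only the Si–O bond, so C6 keeps its configuration, and the non-acidic medium keeps the exocyclic alkene from migrating into the ring.

**Step 21**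
Reactants: 31 (E)-p-coumaric acid
Product: 33 (E)-3-[4-(tert-butyldimethylsilyloxy)phenyl]prop-2-enoic acid, via bis-TBS silyl ester 32 (not isolated)
Conditions: TBSCl, imidazole, DMF, rt; then AcOH–THF–H2O, rt
Reagents that add atoms: tert-butyldimethylsilyl chloride, CC(C)(C)[Si](C)(C)Cl
Why: Exhaustive silylation followed by selective hydrolysis of the much more labile silyl ester leaves the phenol masked and the acid free.

**Step 22**
Reactants: 30 eudesm-4(15)-en-6α-ol; 33 O-TBS p-coumaric acid
Product: 35 (5S,6S,7S,10R)-eudesm-4(15)-en-6-yl (E)-3-[4-(tert-butyldimethylsilyloxy)phenyl]prop-2-enoate, via mixed anhydride 34 (not isolated)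
Conditions: 2,4,6-Cl3C6H2COCl, Et3N, PhMe, rt; then 30, DMAP, PhMe, rt to 60 °C
Reagents that add atoms: none
Why: Yamaguchi esterification delivers a strongly activated acylpyridinium to the hindered equatorial C6 hydroxyl and leaves the C6–O bond intact, so the configuration is retained.

**Step 23**
Reactants: 35 silyl-protected ester
Product: 36 CNP0321375.1, (5S,6S,7S,10R)-eudesm-4(15)-en-6-yl (E)-3-(4-hydroxyphenyl)prop-2-enoate
Conditions: TBAF, AcOH, THF, 0 °C
Reagents that add atoms: none
Why: Buffered fluoride cleaves the phenolic silyl ether rapidly at 0 °C, while the hindered cinnamate ester, its E alkene and the exocyclic methylene are untouched.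

**Compound list**

1 | (S)-4-benzyl-1,3-oxazolidin-2-one | O=C1N[C@@H](Cc2ccccc2)CO1 | starting material
2 | isovaleryl chloride | CC(C)CC(=O)Cl | starting material
3 | (4S)-4-benzyl-3-(3-methylbutanoyl)-1,3-oxazolidin-2-one | CC(C)CC(=O)N1[C@@H](Cc2ccccc2)COC1=O | intermediate
4 | propane-1,3-diol | OCCCO | starting material
5 | sodium 3-hydroxypropan-1-olate | [Na+].[O-]CCCO | intermediate
6 | 3-[(4-methoxybenzyl)oxy]propan-1-ol | COc1ccc(COCCCO)cc1 | intermediate
7 | 3-[(4-methoxybenzyl)oxy]propanal | COc1ccc(COCCC=O)cc1 | intermediate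
8 | dibutylboron (Z)-enolate of 3 | CCCCB(CCCC)O/C(=C\C(C)C)N1[C@@H](Cc2ccccc2)COC1=O | intermediate
9 | dibutylboron aldolate of 10 | O=C(N1[C@@H](Cc2ccccc2)COC1=O)[C@@H](C(C)C)[C@H](OB(CCCC)CCCC)CCOCc1ccc(OC)cc1 | intermediate
10 | (2S,3R) syn aldol imide | O=C(N1[C@@H](Cc2ccccc2)COC1=O)[C@@H](C(C)C)[C@H](O)CCOCc1ccc(OC)cc1 | intermediate
11 | O-TBS aldol imide | O=C(N1[C@@H](Cc2ccccc2)COC1=O)[C@@H](C(C)C)[C@H](O[Si](C)(C)C(C)(C)C)CCOCc1ccc(OC)cc1 | intermediate
12 | (2R,3R) C8 primary alcohol | OC[C@@H](C(C)C)[C@H](O[Si](C)(C)C(C)(C)C)CCOCc1ccc(OC)cc1 | intermediate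
13 | (2S,3R) C8 aldehyde | O=C[C@@H](C(C)C)[C@H](O[Si](C)(C)C(C)(C)C)CCOCc1ccc(OC)cc1 | intermediate
14 | (3R,4R) C8=C9 terminal alkene | C=C[C@@H](C(C)C)[C@H](O[Si](C)(C)C(C)(C)C)CCOCc1ccc(OC)cc1 | intermediate
15 | propyne | CC#C | starting material
16 | sodium benzenesulfinate | [Na+].[O-]S(=O)c1ccccc1 | starting material
17 | benzenesulfonyl iodide | O=S(=O)(I)c1ccccc1 | intermediate
18 | (E)-2-iodo-1-(phenylsulfonyl)prop-1-ene | I/C(C)=C/S(=O)(=O)c1ccccc1 | intermediate
19 | B-alkyl-9-BBN borane from 14 | B1(CC[C@@H](C(C)C)[C@H](O[Si](C)(C)C(C)(C)C)CCOCc2ccc(OC)cc2)C2CCCC1CCC2 | intermediate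
20 | (E)-vinyl sulfone PMB ether | O=S(=O)(c1ccccc1)/C=C(\C)CC[C@@H](C(C)C)[C@H](O[Si](C)(C)C(C)(C)C)CCOCc1ccc(OC)cc1 | intermediate
21 | (E)-vinyl sulfone C4 primary alcohol | O=S(=O)(c1ccccc1)/C=C(\C)CC[C@@H](C(C)C)[C@H](O[Si](C)(C)C(C)(C)C)CCO | intermediate
22 | (E)-vinyl sulfone C4 aldehyde | O=S(=O)(c1ccccc1)/C=C(\C)CC[C@@H](C(C)C)[C@H](O[Si](C)(C)C(C)(C)C)CC=O | intermediate
23 | allylic alcohol (C4 epimers) | O=S(=O)(c1ccccc1)/C=C(\C)CC[C@@H](C(C)C)[C@H](O[Si](C)(C)C(C)(C)C)CC(O)C=C | intermediate
24 | vinyl ketone | O=S(=O)(c1ccccc1)/C=C(\C)CC[C@@H](C(C)C)[C@H](O[Si](C)(C)C(C)(C)C)CC(=O)C=C | intermediate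
25 | (3Z,5S,6S,9E) triene, Diels–Alder precursor | O=S(=O)(c1ccccc1)/C=C(\C)CC[C@@H](C(C)C)[C@H](O[Si](C)(C)C(C)(C)C)/C=C(\O[Si](C)(C)C(C)(C)C)C=C | intermediate
26 | trans-fused cycloadduct (silyl enol ether, 1β-sulfone) | CC(C)(C)[Si](C)(C)OC1=CC[C@@H](S(=O)(=O)c3ccccc3)[C@]2(C)CC[C@@H](C(C)C)[C@H](O[Si](C)(C)C(C)(C)C)[C@@H]12 | intermediate
27 | C4 ketone sulfone | O=C1CC[C@@H](S(=O)(=O)c3ccccc3)[C@]2(C)CC[C@@H](C(C)C)[C@H](O[Si](C)(C)C(C)(C)C)[C@@H]12 | intermediate
28 | 4(15)-methylene sulfone | C=C1CC[C@@H](S(=O)(=O)c3ccccc3)[C@]2(C)CC[C@@H](C(C)C)[C@H](O[Si](C)(C)C(C)(C)C)[C@@H]12 | intermediate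
29 | 6α-(TBSO)eudesm-4(15)-ene | C=C1CCC[C@]2(C)CC[C@@H](C(C)C)[C@H](O[Si](C)(C)C(C)(C)C)[C@@H]12 | intermediate
30 | eudesm-4(15)-en-6α-ol | C=C1CCC[C@]2(C)CC[C@@H](C(C)C)[C@H](O)[C@@H]12 | intermediate
31 | (E)-p-coumaric acid | O=C(O)/C=C/c1ccc(O)cc1 | starting material
32 | bis-TBS p-coumarate (silyl ester, silyl ether) | CC(C)(C)[Si](C)(C)OC(=O)/C=C/c1ccc(O[Si](C)(C)C(C)(C)C)cc1 | intermediate
33 | O-TBS p-coumaric acid | O=C(O)/C=C/c1ccc(O[Si](C)(C)C(C)(C)C)cc1 | intermediate
34 | 2,4,6-trichlorobenzoic mixed anhydride of 33 | O=C(OC(=O)c1c(Cl)cc(Cl)cc1Cl)/C=C/c1ccc(O[Si](C)(C)C(C)(C)C)cc1 | intermediate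
35 | O-TBS protected target ester | C=C1CCC[C@]2(C)CC[C@@H](C(C)C)[C@H](OC(=O)/C=C/c3ccc(O[Si](C)(C)C(C)(C)C)cc3)[C@@H]12 | intermediate
36 | CNP0321375.1 | C=C1CCC[C@]2(C)CC[C@@H](C(C)C)[C@H](OC(=O)/C=C/c3ccc(O)cc3)[C@@H]12 | target

**Step count**

Total step count: 23.
Longest linear sequence: 20 steps, from 4 to 36 (steps 2–8, 10–20, 22 and 23).

**Steps most likely to fail**

**Step 16.** The trisubstituted vinyl sulfone may add too slowly, so that thermal decay of the silyl dienol ether overtakes the cycloaddition. The fallback keeps the same two bonds but raises the diene energy with a second donor (a Danishefsky-type 1-methoxy-3-silyloxydiene), whose polarity again matches C5 with C10 and C2 with C1. It sets out from aldehyde 22.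
- Ethynylmagnesium bromide (THF, −78 °C) would give the propargylic alcohol F1.
- Dess–Martin oxidation would give the ynone F2.
- DABCO-catalysed conjugate addition of methanol would give the (E)-β-methoxy enone F3.
- TBSOTf/Et3N would give the methoxy silyloxy triene F4.
- Heating in toluene near 110 °C should close both rings to the 2β-methoxy cycloadduct F5.
- Dilute HCl in THF would hydrolyse the enol ether with loss of methanol to the enone sulfone F6.
- Hydrogenation of its only C=C bond (H2, Pd/C, EtOAc) comes back to the route at ketone 27.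

**Step 10.** Attack of the aqueous base on the β-iodovinyl sulfone by addition–elimination, base-induced drift of the vinyl sulfone towards the allyl sulfone, or slow transmetalation of the branched borane may erode the coupling. The fallback builds C8–C9 and C10=C1 by olefinations and sets out from aldehyde 13.
- Wittig reaction with 1-(triphenylphosphoranylidene)propan-2-one (PhMe, 90 °C) would give the (E)-enone F7.
- Conjugate reduction with Stryker's reagent would give the methyl ketone F8.
- Horner–Wadsworth–Emmons reaction with diethyl (phenylsulfonyl)methylphosphonate (NaH, THF) would give the vinyl sulfone. Chromatographic separation of the E isomer comes back to the route at 20.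

**Step 18.** Crowding of C4 by C5 and the neighbouring C6 silyl ether may stall the methylenation, and the Lewis-acidic medium may start to strip the silyl ether on long exposure. The fallback is a two-stage Peterson olefination that sets out from ketone 27.
- The small, weakly basic organocerium reagent from Me3SiCH2Li and CeCl3 (THF, −78 °C) would give the β-hydroxysilane F9. Either C4 epimer is usable.
- Elimination with KH in THF comes back to the route at 28.

**Further compounds**

F1 | step 16 | propargylic alcohol (C4 epimers) | O=S(=O)(c1ccccc1)/C=C(\C)CC[C@@H](C(C)C)[C@H](O[Si](C)(C)C(C)(C)C)CC(O)C#C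
F2 | step 16 | ynone | O=S(=O)(c1ccccc1)/C=C(\C)CC[C@@H](C(C)C)[C@H](O[Si](C)(C)C(C)(C)C)CC(=O)C#C
F3 | step 16 | (E)-β-methoxy enone | O=S(=O)(c1ccccc1)/C=C(\C)CC[C@@H](C(C)C)[C@H](O[Si](C)(C)C(C)(C)C)CC(=O)/C=C/OC
F4 | step 16 | methoxy silyloxy triene | O=S(=O)(c1ccccc1)/C=C(\C)CC[C@@H](C(C)C)[C@H](O[Si](C)(C)C(C)(C)C)/C=C(\O[Si](C)(C)C(C)(C)C)/C=C/OC
F5 | step 16 | 2β-methoxy cycloadduct | CC(C)(C)[Si](C)(C)OC1=C[C@@H](OC)[C@@H](S(=O)(=O)c3ccccc3)[C@]2(C)CC[C@@H](C(C)C)[C@H](O[Si](C)(C)C(C)(C)C)[C@@H]12
F6 | step 16 | enone sulfone | O=C1C=C[C@@H](S(=O)(=O)c3ccccc3)[C@]2(C)CC[C@@H](C(C)C)[C@H](O[Si](C)(C)C(C)(C)C)[C@@H]12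
F7 | step 10 | (E)-enone | CC(=O)/C=C/[C@@H](C(C)C)[C@H](O[Si](C)(C)C(C)(C)C)CCOCc1ccc(OC)cc1
F8 | step 10 | methyl ketone | CC(=O)CC[C@@H](C(C)C)[C@H](O[Si](C)(C)C(C)(C)C)CCOCc1ccc(OC)cc1
F9 | step 18 | β-hydroxysilane (C4 epimers) | C[Si](C)(C)CC1(O)CC[C@@H](S(=O)(=O)c3ccccc3)[C@]2(C)CC[C@@H](C(C)C)[C@H](O[Si](C)(C)C(C)(C)C)[C@@H]12
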